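51.0% is the number we start from: the mean of product plus intermediate B at 2.50 h in our earlier runs. The three sums, 50.0%, 52.0% and 51.0%, stand close for readings scattered by 1.5 percentage points, although [coupling partner] ranged from 0.026 M to 0.10 M.

| flask | starting material | coupling partner | remark | time |
|---|---|---|---|---|
| Sunday's | 0.050 M | 0.026 M | run made earlier |  |
| Monday's | 0.050 M | 0.10 M | run made earlier |  |
| Wednesday's | 0.025 M | 0.0525 M | run made earlier |  |
| flask | 0.050 M | 0.0525 M |  | 3.0 h |

| run | time / h | product / % | intermediate B / % |
|---|---|---|---|
| Sunday's | 0.667 | 3 | 21 |
| Sunday's | 1.33 | 5 | 26 |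
| Sunday's | 2.00 | 10 | 35 |
| Sunday's | 2.50 | 13 | 37 |
| Monday's | 0.200 | 0 | 8 |
| Monday's | 0.417 | 3 | 13 |
| Monday's | 1.00 | 12 | 18 |
| Monday's | 2.50 | 36 | 16 |
| Wednesday's | 0.667 | 3 | 16 |
| Wednesday's | 1.33 | 13 | 21 |
| Wednesday's | 2.00 | 21 | 26 |
| Wednesday's | 2.50 | 24 | 27 |

(readings scatter by 1.5 percentage points)

- the reaction counts as stopped when no species that holds the starting material changes by six tenths of a point or more over the second half of the time

* at 3.0 h, what has stopped the reaction, if anything has (all of the starting material has reacted / forward and back rates have come level / the coupling partner has run out first / it is still moving)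
* how much product there is at 3.0 h, in percent of the starting material charged
* how much intermediate B there is at 3.0 h, in percent of the starting material charged
* how much intermediate E there is at 3.0 h, in percent of the starting material charged

So we treat this sum as blind to the partner and carry it forward to 3.0 h. Sunday's and Wednesday's runs gained on average 4.5 points from 2.00 h to 2.50 h. Replacing the curve by that mean step for the equally long stretch to 3.0 h gives the joint yield, product plus intermediate B at that time, of 55.5%. With the sum still gaining, we expect the flask to be still moving.

Next comes the split, product over intermediate B, a kind of selectivity, which we assume holds over the last step. Wednesday's run, at the flask's own [coupling partner], read 0.889, which would give 26.1% product. That link is weak, since Wednesday's run held half the starting material. We reforge it at the flask's [starting material]: the split read at 2.50 h in Sunday's and Monday's runs rises between them as [coupling partner] to the power 1.38, and if we assume that power law holds, we get 0.926 at 0.0525 M. We commit to 26.7% product and 28.8% intermediate B. Intermediate E was never read, so it lies among the remaining 44.5%.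

The forecast, noting “Starting material and partner both remain”, said it is still moving, with product 29%, intermediate B 31% and intermediate E 9%. The flask shows that it is still moving, with product 26.0%, intermediate B 31.1% and intermediate E 16.5%.

    starting material ⇌ intermediate A (K = 1.60, k = 0.00170 s⁻¹)
    starting material → intermediate B (k = 2.40 × 10⁻⁴ s⁻¹)
    intermediate A ⇌ intermediate C (K = 0.370, k = 0.00280 s⁻¹)
    coupling partner + intermediate A → intermediate D (k = 0.00450 M⁻¹ s⁻¹)
    coupling partner + intermediate B ⇌ intermediate E (K = 22.0 M⁻¹, k = 0.00260 M⁻¹ s⁻¹)
    intermediate D → product (k = 2.70 × 10⁻⁴ s⁻¹)
    intermediate E ⇌ product (K = 1.30, k = 2.50 × 10⁻⁴ s⁻¹)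

At 3.00 h this flask makes intermediate B 5.39 times faster than it uses it up, each step taken net. Intermediate B stood at 24.0% at 1.50 h, and at 3.00 h it holds, together with product, 57.1%, against our joint yield of 55.5%. For the neighbour flask with 0.021 M of coupling partner, the same joint yield and a split of 0.262 give 11.5% product and 44.0% intermediate B. That neighbour flask holds 12.2% product and 44.6% intermediate B.

The data come from a simulation on assumed constants; scatter was added.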